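**Direct plan and its weak points**

A direct plan would leave the lower unit intact and build the upper unit on it: the C6′ aldehyde A1 of perbenzylated 8′-bromoepicatechin gallate would take up bromomagnesium 3,5-bis(benzyloxy)phenoxide to give benzhydrol A2.
The ortho-quinone methide of A2 would close ring C in a chiral-phosphoric-acid-catalysed hetero-Diels–Alder reaction with silyl enol ether A3 (to silyl ketal A4); silane reduction at C2 (to protected dimer A5) and hydrogenolysis would follow.
Its weakest steps would be: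
(a) the hetero-Diels–Alder ring closure, because C3 and C4 would be set on the most valuable intermediate by a catalyst that must override a large chiral substrate, with facial and endo/exo selectivity unproven for so crowded a quinone methide;
(b) the ionic reduction of the C2 ketal, because the 2,3-cis relation would rest on a conformational argument only and BF3 would act next to the acid-labile C4–C6′ bond;
(c) the formylation and phenoxide addition, because two further operations on the already elaborated lower unit would add only one carbon between two benzyloxy groups and a carbinol centre that forms without control and is destroyed again.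

**Plan of the new route**

Cuts: first the C4–C6′ bond (C4 cation of a protected epiafzelechin plus C6′ of perbenzylated 8′-bromoepicatechin gallate, itself assembled from (−)-epicatechin and tri-O-benzylgallic acid); then, in the upper unit alone, the C3–H bond with the C2 configuration (racemic flavan-3-one) and the O1–C2 bond (chalcone).
Ring order: rings A and B are bought, ring C is closed early with no stereochemical demand, rings D, E and F come intact from (−)-epicatechin and the galloyl ring from the benzylated acid, and the two halves are joined last.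
Enabling feature: C2 of the upper unit is benzylic to ring B and bonded to O1, so in the C3 ketone it is an acidic α-carbon that inverts through the O1–C2=C3 enol; one chiral reduction should therefore turn the whole racemate into the (2R,3R)-cis alcohol.
C4 then needs no reagent control: the axial C3–OH sends C6′ to the β face of the planar C4 cation from either C4 epimer; bromine on C8′ leaves C6′ as the only open position of ring D, and bromine on C8 removes the most nucleophilic carbon of the upper unit.
So no ring is closed and no stereocentre is set by a catalyst on a dimeric intermediate, C2 is never reduced from a ketal, and the lower unit needs three routine operations and no carbon chain on C6′.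

Key step: step 5

Assumptions: ketone 1 and acid 16 are bought as such. In step 5 the catalyst antipode is the one that reduces (2R)-8 on the Si face of C3; the sense of induction would be established in a trial run (TsDPEN = N-tosyl-1,2-diphenylethane-1,2-diamine).

**Route**

Step 1
Reactants: 1 1-[2,4-bis(benzyloxy)-6-hydroxyphenyl]ethanone; 2 4-(benzyloxy)benzaldehyde
Product: 3 (E)-1-[2,4-bis(benzyloxy)-6-hydroxyphenyl]-3-[4-(benzyloxy)phenyl]prop-2-en-1-one (2′-hydroxychalcone)
Conditions: KOH (50% aq.), EtOH/THF, rt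
Reagents that add atoms: none
Why: Claisen–Schmidt condensation, in which the ketone enolate adds to the non-enolisable aldehyde and the aldol dehydrates to the (E)-enone, while the chelated 2′-phenoxide flanked by the 6′-benzyloxy group holds back cyclisation to the flavanone.

Step 2
Reactants: 3 2′-hydroxychalcone
Product: 6 rac-5,7-bis(benzyloxy)-2-[4-(benzyloxy)phenyl]-2H-chromene (flav-3-ene), via allylic alcohol 4 (not isolated), via ortho-quinone methide 5 (not isolated)
Conditions: NaBH4, THF/EtOH, reflux; then aq. AcOH, rt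
Reagents that add atoms: none
Why: Hydride 1,2-reduction gives allylic alcohol 4, its benzylic hydroxyl group leaves with help of the ortho-phenoxide to give quinone methide 5, and oxa-6π electrocyclisation (O1–C2 bond) closes ring C as the 2H-chromene; C2 forms as a racemate, which does not matter because it is equilibrated in step 5.

Step 3
Reactants: 6 flav-3-ene
Product: 7 rac-(2R*,3S*)-5,7-bis(benzyloxy)-2-[4-(benzyloxy)phenyl]chroman-3-ol (2,3-trans)
Conditions: BH3·THF, THF, 0 °C to rt; then NaOH, H2O2, 0 °C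
Reagents that add atoms: hydrogen peroxide, OO
Why: Hydroboration–oxidation of the styrene-type C3=C4 bond places boron on C3 (the electron-rich ring A supports positive charge at C4) anti to the C2 aryl group and oxidation with retention gives the trans alcohol, whose relative and absolute configuration are both erased in steps 4 and 5.

Step 4
Reactants: 7 rac-trans-flavan-3-ol
Product: 8 rac-5,7-bis(benzyloxy)-2-[4-(benzyloxy)phenyl]chroman-3-one (flavan-3-one)
Conditions: Dess–Martin periodinane, CH2Cl2, 0 °C to rt, argon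
Reagents that add atoms: none
Why: Dess–Martin oxidation under neutral conditions converts the secondary alcohol into the ketone without touching the benzyl ethers or the electron-rich ring A, and the enolisable ketone is used at once.

Step 5
Reactants: 8 rac-flavan-3-one
Product: 9 (2R,3R)-5,7-bis(benzyloxy)-2-[4-(benzyloxy)phenyl]chroman-3-ol (tri-O-benzyl-(−)-epiafzelechin)
Conditions: the appropriate enantiomer of RuCl(TsDPEN)(p-cymene) (2 mol %), HCO2H/Et3N (1:1), CH2Cl2, 30 °C, argon
Reagents that add atoms: none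
Why: Proposed new method: Et3N should keep (2R)- and (2S)-8 in rapid equilibrium through the O1–C2=C3 enol, because C2–H is at once α to the C3 carbonyl group, benzylic to ring B and on the carbon that carries O1, while the ruthenium hydride of the chiral amido complex, regenerated from formate, passes H− and H+ to the C3 carbonyl group of the better-fitting (2R)-enantiomer through the six-membered outer-sphere Ru–H···C=O···H–N transition state. The closest known reaction type is transfer hydrogenation with dynamic kinetic resolution of racemic α-aryl cyclic ketones (2-aryl-1-tetralones, 1-aryl-2-tetralones, isoflavanones) to cis alcohols with the same catalysts. No ring is closed. C3 is set by the catalyst (hydride to the Si face of the carbonyl group), C2 by selection of one of the two equilibrating enantiomers, and their cis relation by hydride delivery anti to the pseudo-equatorial ring B aryl group, the same substrate bias that makes bulky hydrides give 2,3-cis-flavan-3-ols from flavan-3-ones. The step needs epimerisation faster than reduction, discrimination between the enantiomers and cis selectivity; the doubly activated C2–H, the fact that the other α-carbon (C4) is a plain CH2 group whose enolisation is harmless, and the half-chair of ring C should secure these, and benzyl ethers and ring A are inert to the catalyst.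

Step 6
Reactants: 9 tri-O-benzyl-(−)-epiafzelechin
Product: 10 (2R,3R)-8-bromo-5,7-bis(benzyloxy)-2-[4-(benzyloxy)phenyl]chroman-3-ol
Conditions: NBS (1.0 equiv), CH2Cl2, −78 °C to −20 °C
Reagents that add atoms: N-bromosuccinimide, O=C1CCC(=O)N1Br
Why: Electrophilic aromatic bromination, in which the trioxygenated ring A is far more reactive than ring B and 5,7-di-O-benzyl flavan-3-ols are attacked at C8 at low temperature, so the most nucleophilic carbon of the upper unit is closed before its C4 cation is made.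

Step 7
Reactants: 10 8-bromo-tri-O-benzylepiafzelechin
Product: 12 (2R,3R,4S)-8-bromo-5,7-bis(benzyloxy)-2-[4-(benzyloxy)phenyl]-4-(2-ethoxyethoxy)chroman-3-ol (4β ether), via C4 carbocation hydroquinonate ion pair 11 (not isolated)
Conditions: DDQ (2 equiv), 2-ethoxyethanol (5 equiv), CH2Cl2, rt
Reagents that add atoms: 2-ethoxyethanol, CCOCCO
Why: Benzylic oxidation by hydride abstraction, in which DDQ takes the hydride from C4 (the only C–H ortho and para to the three ring A oxygen atoms) to give the cation paired with the DDQ-derived hydroquinone monoanion (11), and the alcohol traps the cation anti to the axial C3–OH to give the 4β ether, whose C4 configuration is lost again in step 11.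

Step 8
Reactants: 13 (−)-epicatechin
Product: 14 (2R,3R)-5,7-bis(benzyloxy)-2-[3,4-bis(benzyloxy)phenyl]chroman-3-ol (tetra-O-benzyl-(−)-epicatechin)
Conditions: BnBr (4.4 equiv), K2CO3, DMF, 0 °C to rt, argon
Reagents that add atoms: benzyl bromide, BrCc1ccccc1
Why: Williamson ether synthesis on the four phenols, which K2CO3 deprotonates while the aliphatic 3′-OH stays neutral; working at or below room temperature under argon should limit C-benzylation of ring D and base-induced epimerisation at C2′, so both stereocentres are carried over unchanged.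

Step 9
Reactants: 14 tetra-O-benzyl-(−)-epicatechin
Product: 15 (2R,3R)-8-bromo-5,7-bis(benzyloxy)-2-[3,4-bis(benzyloxy)phenyl]chroman-3-ol
Conditions: NBS (1.0 equiv), CH2Cl2, −78 °C to 0 °C
Reagents that add atoms: N-bromosuccinimide, O=C1CCC(=O)N1Br
Why: Electrophilic aromatic bromination, in which ring D is the only trioxygenated ring (ring E is a catechol diether) and 5,7-di-O-benzyl flavan-3-ols are attacked at C8′ at low temperature, which leaves C6′ as the single free and nucleophilic position of ring D.

Step 10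
Reactants: 15 8′-bromo-tetra-O-benzylepicatechin; 16 3,4,5-tris(benzyloxy)benzoic acid
Product: 17 (2R,3R)-8-bromo-5,7-bis(benzyloxy)-2-[3,4-bis(benzyloxy)phenyl]chroman-3-yl 3,4,5-tris(benzyloxy)benzoate
Conditions: DCC, DMAP (cat.), CH2Cl2, rt
Reagents that add atoms: none
Why: Steglich esterification, in which the N-acylpyridinium ion formed from 16 acylates the axial secondary 3′-OH without touching a stereocentre, while the aryl bromide and the benzyl ethers are inert.

Step 11
Reactants: 12 4β-(2-ethoxyethoxy) upper unit; 17 8′-bromo lower unit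
Product: 19 deca-O-benzyl-8,8′-dibromo-epiafzelechin-(4β→6)-epicatechin 3′-O-gallate (free 3-OH; upper unit 2,3-cis-3,4-trans; lower unit 2′R,3′R), via C4 carbocation alkoxytrifluoroborate ion pair 18 (not isolated)
Conditions: 17 (2 equiv), BF3·OEt2 (1.2 equiv), 4 Å MS, CH2Cl2, −78 °C to −30 °C; 12 added slowly
Reagents that add atoms: none
Why: Lewis-acid-mediated Friedel–Crafts alkylation (SN1), in which BF3 binds the ether oxygen of either C4 epimer of 12 and ionisation gives the same planar cation paired with the (2-ethoxyethoxy)trifluoroborate anion (18), C6′ of 17 attacks anti to the axial C3–OH to give the 3,4-trans (4β) bond, and self-condensation is held back by the C8 bromine together with slow addition of 12 to excess 17.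

Step 12
Reactants: 19 protected dibromo dimer
Product: 20 epiafzelechin-(4β→6)-epicatechin 3′-O-gallate (target; upper unit 2R,3R,4S; lower unit 2′R,3′R)
Conditions: H2 (1 atm), Pd(OH)2/C, NaOAc, THF/MeOH/H2O, rt; filtration under argon
Reagents that add atoms: none
Why: Heterogeneous hydrogenolysis should remove the ten benzyl ethers and both aryl C–Br bonds in one operation while NaOAc buffers the HBr, and the ester, both pyran rings, the C4–C6′ bond and the five stereocentres should be unaffected at room temperature and 1 atm.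

**Compound list**

1 | 1-[2,4-bis(benzyloxy)-6-hydroxyphenyl]ethanone | CC(=O)c1c(O)cc(OCc2ccccc2)cc1OCc1ccccc1 | starting material
2 | 4-(benzyloxy)benzaldehyde | O=Cc1ccc(OCc2ccccc2)cc1 | starting material
3 | (E)-1-[2,4-bis(benzyloxy)-6-hydroxyphenyl]-3-[4-(benzyloxy)phenyl]prop-2-en-1-one | O=C(/C=C/c1ccc(OCc2ccccc2)cc1)c1c(O)cc(OCc2ccccc2)cc1OCc1ccccc1 | intermediate
4 | (E)-1-[2,4-bis(benzyloxy)-6-hydroxyphenyl]-3-[4-(benzyloxy)phenyl]prop-2-en-1-ol (racemic carbinol) | OC(/C=C/c1ccc(OCc2ccccc2)cc1)c1c(O)cc(OCc2ccccc2)cc1OCc1ccccc1 | intermediate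
5 | 3,5-bis(benzyloxy)-6-[(E)-3-(4-(benzyloxy)phenyl)prop-2-enylidene]cyclohexa-2,4-dien-1-one (ortho-quinone methide, styryl group cis to C=O) | O=C1C=C(OCc2ccccc2)C=C(OCc2ccccc2)/C1=C/C=C/c1ccc(OCc2ccccc2)cc1 | intermediate
6 | rac-5,7-bis(benzyloxy)-2-[4-(benzyloxy)phenyl]-2H-chromene (racemate, C2 undefined) | C1=Cc2c(OCc3ccccc3)cc(OCc3ccccc3)cc2OC1c1ccc(OCc2ccccc2)cc1 | intermediate
7 | rac-(2R*,3S*)-5,7-bis(benzyloxy)-2-[4-(benzyloxy)phenyl]chroman-3-ol (2,3-trans; racemate, one enantiomer drawn) | O[C@H]1Cc2c(OCc3ccccc3)cc(OCc3ccccc3)cc2O[C@@H]1c1ccc(OCc2ccccc2)cc1 | intermediate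
8 | rac-5,7-bis(benzyloxy)-2-[4-(benzyloxy)phenyl]chroman-3-one (racemate, C2 undefined) | O=C1Cc2c(OCc3ccccc3)cc(OCc3ccccc3)cc2OC1c1ccc(OCc2ccccc2)cc1 | intermediate
9 | (2R,3R)-5,7-bis(benzyloxy)-2-[4-(benzyloxy)phenyl]chroman-3-ol | O[C@@H]1Cc2c(OCc3ccccc3)cc(OCc3ccccc3)cc2O[C@@H]1c1ccc(OCc2ccccc2)cc1 | intermediate
10 | (2R,3R)-8-bromo-5,7-bis(benzyloxy)-2-[4-(benzyloxy)phenyl]chroman-3-ol | O[C@@H]1Cc2c(OCc3ccccc3)cc(OCc3ccccc3)c(Br)c2O[C@@H]1c1ccc(OCc2ccccc2)cc1 | intermediate
11 | ion pair of the C4 carbocation of 10 (cation stabilised by O1, O5 and O7; C2 and C3 as in 10) with 2,3-dichloro-5,6-dicyano-4-hydroxyphenolate | O[C@@H]1[CH+]c2c(OCc3ccccc3)cc(OCc3ccccc3)c(Br)c2O[C@@H]1c1ccc(OCc2ccccc2)cc1.[O-]c1c(Cl)c(Cl)c(O)c(C#N)c1C#N | intermediate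
12 | (2R,3R,4S)-8-bromo-5,7-bis(benzyloxy)-2-[4-(benzyloxy)phenyl]-4-(2-ethoxyethoxy)chroman-3-ol (4β, 3,4-trans) | CCOCCO[C@H]1c2c(OCc3ccccc3)cc(OCc3ccccc3)c(Br)c2O[C@H](c2ccc(OCc3ccccc3)cc2)[C@@H]1O | intermediate
13 | (−)-epicatechin | O[C@@H]1Cc2c(O)cc(O)cc2O[C@@H]1c1ccc(O)c(O)c1 | starting material
14 | (2R,3R)-5,7-bis(benzyloxy)-2-[3,4-bis(benzyloxy)phenyl]chroman-3-ol | O[C@@H]1Cc2c(OCc3ccccc3)cc(OCc3ccccc3)cc2O[C@@H]1c1ccc(OCc2ccccc2)c(OCc2ccccc2)c1 | intermediate
15 | (2R,3R)-8-bromo-5,7-bis(benzyloxy)-2-[3,4-bis(benzyloxy)phenyl]chroman-3-ol | O[C@@H]1Cc2c(OCc3ccccc3)cc(OCc3ccccc3)c(Br)c2O[C@@H]1c1ccc(OCc2ccccc2)c(OCc2ccccc2)c1 | intermediate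
16 | 3,4,5-tris(benzyloxy)benzoic acid | OC(=O)c1cc(OCc2ccccc2)c(OCc2ccccc2)c(OCc2ccccc2)c1 | starting material
17 | (2R,3R)-8-bromo-5,7-bis(benzyloxy)-2-[3,4-bis(benzyloxy)phenyl]chroman-3-yl 3,4,5-tris(benzyloxy)benzoate | O=C(O[C@@H]1Cc2c(OCc3ccccc3)cc(OCc3ccccc3)c(Br)c2O[C@@H]1c1ccc(OCc2ccccc2)c(OCc2ccccc2)c1)c1cc(OCc2ccccc2)c(OCc2ccccc2)c(OCc2ccccc2)c1 | intermediate
18 | ion pair of the same C4 carbocation (C2 and C3 as in 12) with (2-ethoxyethoxy)trifluoroborate | O[C@@H]1[CH+]c2c(OCc3ccccc3)cc(OCc3ccccc3)c(Br)c2O[C@@H]1c1ccc(OCc2ccccc2)cc1.CCOCCO[B-](F)(F)F | intermediate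
19 | deca-O-benzyl-8,8′-dibromo-epiafzelechin-(4β→6)-epicatechin 3′-O-gallate (upper unit: free 3-OH, 5,7-di-OBn, ring B 4-OBn, 8-Br, 2,3-cis-3,4-trans; lower unit: hepta-O-benzyl, 8′-Br, 2′R,3′R) | O=C(O[C@@H]1Cc2c(c(Br)c(OCc3ccccc3)c([C@H]3c4c(OCc5ccccc5)cc(OCc5ccccc5)c(Br)c4O[C@H](c4ccc(OCc5ccccc5)cc4)[C@@H]3O)c2OCc2ccccc2)O[C@@H]1c1ccc(OCc2ccccc2)c(OCc2ccccc2)c1)c1cc(OCc2ccccc2)c(OCc2ccccc2)c(OCc2ccccc2)c1 | intermediate
20 | epiafzelechin-(4β→6)-epicatechin 3′-O-gallate (upper unit 2R,3R,4S; lower unit 2′R,3′R) | O=C(O[C@@H]1Cc2c(cc(O)c([C@H]3c4c(O)cc(O)cc4O[C@H](c4ccc(O)cc4)[C@@H]3O)c2O)O[C@@H]1c1ccc(O)c(O)c1)c1cc(O)c(O)c(O)c1 | target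

**Step count and risks**

Total steps: 12. Longest linear sequence: 9 (steps 1 to 7, 11 and 12); steps 8 to 10 form the second branch.

Steps most likely to fail:

1. Step 5 (proposed new method). Epimerisation at C2 may be slower than reduction, so that the step becomes a simple kinetic resolution and loses half the material, or the catalyst may discriminate poorly between the two enantiomers. The fallback uses known chemistry, sets out from 8 and returns at 9. LiBH(s-Bu)3 (L-Selectride) in THF at −78 °C reduces racemic 8 from the face anti to ring B and should give the racemic 2,3-cis alcohol, that is 9 together with its (2S,3S)-enantiomer F1. Preparative chromatography on a chiral stationary phase (cellulose tris(3,5-dimethylphenylcarbamate)) separates the two. F1 is oxidised back to 8 with Dess–Martin periodinane, racemised with DBU and recycled.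

2. Step 11. Attack of the hindered ring D, which carries bromine and sits next to the bulky ester, may be slow, so that the C4 cation is consumed by ring A of a second upper unit or by elimination. The fallback joins the units before the galloyl group is present; it sets out from 12 and 15 and returns at 20. The 3-OH of 12 is benzylated (NaH, BnBr, DMF, 0 °C) to the 3-O-benzyl ether F2. F2 and the alcohol 15 (3 equiv), a smaller and more electron-rich nucleophile than ester 17, are coupled with BF3·OEt2 in CH2Cl2 at −78 °C to the 4β→6 dimer F3, whose only free hydroxyl group is the 3′-OH. F3 is esterified with acid 16 (DCC, DMAP, CH2Cl2) to the undeca-O-benzyl dibromo dimer gallate F4. Hydrogenolysis of F4 under the conditions of step 12 gives 20.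

3. Step 12. Bromide released at the catalyst surface may poison the palladium so that debenzylation stalls at partly protected stages, or HBr formed locally may cleave the acid-labile interflavan bond before the buffer takes it up. The fallback separates dehalogenation from debenzylation; it sets out from 19 and returns at 20. Radical hydrodebromination (Bu3SnH, AIBN, toluene, 90 °C) removes both aryl bromine atoms and should give the bromine-free deca-O-benzyl dimer gallate F5. Hydrogenolysis of F5 (H2, 1 atm, Pd(OH)2/C, THF/MeOH/H2O, rt) then proceeds without any halide or acid being formed and gives 20.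

Further compounds
F1 | step 5 | (2S,3S)-5,7-bis(benzyloxy)-2-[4-(benzyloxy)phenyl]chroman-3-ol (enantiomer of 9) | O[C@H]1Cc2c(OCc3ccccc3)cc(OCc3ccccc3)cc2O[C@H]1c1ccc(OCc2ccccc2)cc1
F2 | step 11 | 3-O-benzyl ether of 12: 8-bromo-3,5,7-tris(benzyloxy)-2-[4-(benzyloxy)phenyl]-4β-(2-ethoxyethoxy)chroman (2,3-cis-3,4-trans) | CCOCCO[C@H]1c2c(OCc3ccccc3)cc(OCc3ccccc3)c(Br)c2O[C@H](c2ccc(OCc3ccccc3)cc2)[C@@H]1OCc1ccccc1
F3 | step 11 | octa-O-benzyl-8,8′-dibromo-epiafzelechin-(4β→6)-epicatechin with 3-OBn on the upper unit and free 3′-OH on the lower unit | O[C@@H]1Cc2c(c(Br)c(OCc3ccccc3)c([C@H]3c4c(OCc5ccccc5)cc(OCc5ccccc5)c(Br)c4O[C@H](c4ccc(OCc5ccccc5)cc4)[C@@H]3OCc3ccccc3)c2OCc2ccccc2)O[C@@H]1c1ccc(OCc2ccccc2)c(OCc2ccccc2)c1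
F4 | step 11 | undeca-O-benzyl-8,8′-dibromo-epiafzelechin-(4β→6)-epicatechin 3′-O-gallate | O=C(O[C@@H]1Cc2c(c(Br)c(OCc3ccccc3)c([C@H]3c4c(OCc5ccccc5)cc(OCc5ccccc5)c(Br)c4O[C@H](c4ccc(OCc5ccccc5)cc4)[C@@H]3OCc3ccccc3)c2OCc2ccccc2)O[C@@H]1c1ccc(OCc2ccccc2)c(OCc2ccccc2)c1)c1cc(OCc2ccccc2)c(OCc2ccccc2)c(OCc2ccccc2)c1
F5 | step 12 | deca-O-benzyl-epiafzelechin-(4β→6)-epicatechin 3′-O-gallate (no bromine; free 3-OH on the upper unit) | O=C(O[C@@H]1Cc2c(cc(OCc3ccccc3)c([C@H]3c4c(OCc5ccccc5)cc(OCc5ccccc5)cc4O[C@H](c4ccc(OCc5ccccc5)cc4)[C@@H]3O)c2OCc2ccccc2)O[C@@H]1c1ccc(OCc2ccccc2)c(OCc2ccccc2)c1)c1cc(OCc2ccccc2)c(OCc2ccccc2)c(OCc2ccccc2)c1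
A1 | direct plan | (2R,3R)-8-bromo-6-formyl-5,7-bis(benzyloxy)-2-[3,4-bis(benzyloxy)phenyl]chroman-3-yl 3,4,5-tris(benzyloxy)benzoate | O=C(O[C@@H]1Cc2c(OCc3ccccc3)c(C=O)c(OCc3ccccc3)c(Br)c2O[C@@H]1c1ccc(OCc2ccccc2)c(OCc2ccccc2)c1)c1cc(OCc2ccccc2)c(OCc2ccccc2)c(OCc2ccccc2)c1
A2 | direct plan | benzhydrol: A1 with the formyl group changed to CH(OH)-[2-hydroxy-4,6-bis(benzyloxy)phenyl] (carbinol centre undefined) | O=C(O[C@@H]1Cc2c(OCc3ccccc3)c(C(O)c3c(O)cc(OCc4ccccc4)cc3OCc3ccccc3)c(OCc3ccccc3)c(Br)c2O[C@@H]1c1ccc(OCc2ccccc2)c(OCc2ccccc2)c1)c1cc(OCc2ccccc2)c(OCc2ccccc2)c(OCc2ccccc2)c1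
A3 | direct plan | (Z)-[2-(benzyloxy)-1-(4-(benzyloxy)phenyl)ethenyloxy](tert-butyl)dimethylsilane | CC(C)(C)[Si](C)(C)O/C(c1ccc(OCc2ccccc2)cc1)=C\OCc1ccccc1
A4 | direct plan | C2 silyl ketal of the protected dimer (2-OTBS, 3-OBn, C4 linked to C6′ of the 8′-bromo lower unit) | O=C(O[C@@H]1Cc2c(c(Br)c(OCc3ccccc3)c([C@H]3c4c(OCc5ccccc5)cc(OCc5ccccc5)cc4O[C@@](O[Si](C)(C)C(C)(C)C)(c4ccc(OCc5ccccc5)cc4)[C@@H]3OCc3ccccc3)c2OCc2ccccc2)O[C@@H]1c1ccc(OCc2ccccc2)c(OCc2ccccc2)c1)c1cc(OCc2ccccc2)c(OCc2ccccc2)c(OCc2ccccc2)c1
A5 | direct plan | undeca-O-benzyl-8′-bromo-epiafzelechin-(4β→6)-epicatechin 3′-O-gallate | O=C(O[C@@H]1Cc2c(c(Br)c(OCc3ccccc3)c([C@H]3c4c(OCc5ccccc5)cc(OCc5ccccc5)cc4O[C@H](c4ccc(OCc5ccccc5)cc4)[C@@H]3OCc3ccccc3)c2OCc2ccccc2)O[C@@H]1c1ccc(OCc2ccccc2)c(OCc2ccccc2)c1)c1cc(OCc2ccccc2)c(OCc2ccccc2)c(OCc2ccccc2)c1
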